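**Assumption:** vidalol A has no stereocentre (it is achiral), so the SMILES defines it fully and no enantiocontrol is needed.

**Retrosynthetic overview**
1. Key disconnection, aryl C–O: the C5–OH of the dibromocatechol ring comes from Cu-catalysed hydroxylation of one C–Br of the symmetric dibromophenol 1 (giving 2); the bromide expelled is put back at C2 in the same pot (giving 3).
2. Diarylmethane C–C: phloroglucinol 4 is C-benzylated by lanosol 5 (made in the flask from 3) through its p-quinone methide, giving 6.
3. Last C–Br: monobromination of the phloroglucinol ring of 6 gives vidalol A 7.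
4. No ring is built: both benzene rings are bought (1 and 4), and the route needs no protecting groups.

**Route**

Step 1
Reactants: 1 3,5-dibromo-4-hydroxybenzaldehyde
Product: 3 2,3-dibromo-4,5-dihydroxybenzaldehyde, via 3-bromo-4,5-dihydroxybenzaldehyde 2 (not isolated)
Conditions: Cu2O (5 mol%), NaOH (5 equiv), degassed H2O, 100 °C, N2; then 0 °C, H2SO4 (to 2 M), MeCN, 30% H2O2 (1.05 equiv), 0 → 20 °C, one pot
Reagents that add atoms: sodium hydroxide, [Na+].[OH-]
Why: Proposed new method: a bromide-recycling hydroxylation, in which Cu(I) inserts into a C–Br ortho to the phenoxide and hydroxide exchange with C–O reductive elimination gives the catecholate dianion of 2, which is too electron-rich for a second insertion; after acidification H2O2 oxidises the one equivalent of expelled bromide to HOBr/Br2, which substitutes C2 (para to the new OH, the same site preference as in the known bromination of 5-bromovanillin to 5,6-dibromovanillin), so the net change is a formal 1,3-shift of Br with insertion of O and over-bromination is excluded by stoichiometry; the closest known reactions are the Ullmann-type Cu-catalysed hydroxylation of o-bromophenols and the H2O2/HBr oxidative bromination of phenols, and their merger with reuse of the leaving group is new.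

Step 2
Reactants: 3 2,3-dibromo-4,5-dihydroxybenzaldehyde; 4 phloroglucinol (benzene-1,3,5-triol)
Product: 6 2-(2,3-dibromo-4,5-dihydroxybenzyl)benzene-1,3,5-triol, via lanosol 5 (not isolated)
Conditions: NaBH4 (1.5 equiv), THF/H2O 4:1, 0 °C; then 4 (5 equiv), 2 M HCl to pH 1, 40 °C, N2
Reagents that add atoms: none
Why: NaBH4 reduces the aldehyde to lanosol, whose 4-OH para to the carbinol lets acid ionise it to a p-quinone methide that the large excess of very nucleophilic phloroglucinol traps at carbon (Friedel–Crafts benzylation; the three ring positions of 4 are equivalent and the excess, removed by water wash, suppresses double benzylation); no stereocentre is formed.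

Step 3
Reactants: 6 2-(2,3-dibromo-4,5-dihydroxybenzyl)benzene-1,3,5-triol
Product: 7 vidalol A, 2-bromo-4-[(2,3-dibromo-4,5-dihydroxyphenyl)methyl]benzene-1,3,5-triol
Conditions: NBS (1.0 equiv, added over 1 h), THF, −78 → −40 °C, dark
Reagents that add atoms: N-bromosuccinimide, O=C1CCC(=O)N1Br
Why: Electrophilic aromatic bromination (SEAr) takes place on the phloroglucinol ring, which is far more nucleophilic than the deactivated dibromocatechol ring, and since its two free positions are equivalent only one regioisomer can form, while one equivalent of NBS at low temperature holds the reaction at monobromination; no stereocentre is formed.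

**Compound list**
1 | 3,5-dibromo-4-hydroxybenzaldehyde | O=Cc1cc(Br)c(O)c(Br)c1 | starting material
2 | 3-bromo-4,5-dihydroxybenzaldehyde | O=Cc1cc(O)c(O)c(Br)c1 | intermediate
3 | 2,3-dibromo-4,5-dihydroxybenzaldehyde | O=Cc1cc(O)c(O)c(Br)c1Br | intermediate
4 | phloroglucinol (benzene-1,3,5-triol) | Oc1cc(O)cc(O)c1 | starting material
5 | lanosol (2,3-dibromo-4,5-dihydroxybenzyl alcohol) | OCc1cc(O)c(O)c(Br)c1Br | intermediate
6 | 2-(2,3-dibromo-4,5-dihydroxybenzyl)benzene-1,3,5-triol | Oc1cc(Cc2c(O)cc(O)cc2O)c(Br)c(Br)c1O | intermediate
7 | vidalol A | Oc1cc(Cc2c(O)cc(O)c(Br)c2O)c(Br)c(Br)c1O | target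

**Total step count:** 3
**Longest linear sequence:** 3 (1 → 3 → 6 → 7)

**Steps most likely to fail**

Step 1 (the proposed new step). The risks are a second hydroxylation, oxidation of catechol 2 by H2O2 in the presence of copper, and ipso-bromination with loss of the formyl group. The fallback uses known chemistry, sets out from 1 and comes back at 3. The one-pot relay is given up and the expelled bromide is discarded. Compound 1 is hydroxylated under classical Ullmann conditions (NaOH, Cu powder, H2O, reflux, N2), and 3-bromo-4,5-dihydroxybenzaldehyde 2 is isolated by acidification and crystallisation, free of copper. In a separate operation 2 is brominated with an external electrophile (Br2, 1.05 equiv, NaOAc, AcOH, 20 °C) to give 3. This fallback makes no compound outside the list (F0).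

Step 3. The risk is that the second equivalent position of the phloroglucinol ring also brominates, giving a mixture of 6, 7 and the dibromide. The fallback sets out from 3 and comes back at 7, and brings the ring-B bromine in with the building block. Compound 3 is reduced with NaBH4 and lanosol 5 is isolated. Lanosol is used to benzylate commercial 2-bromo-1,3,5-trimethoxybenzene (COc1cc(OC)c(Br)c(OC)c1, 3 equiv, TFA, CH2Cl2, 20 °C), whose two free positions are equivalent. This gives 3,4-dibromo-5-[(3-bromo-2,4,6-trimethoxyphenyl)methyl]benzene-1,2-diol F4. Demethylation with BBr3 (CH2Cl2, −78 → 0 °C) gives 7.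

Step 2. The risks are self-condensation of lanosol and double benzylation of phloroglucinol in the one-pot reduction/benzylation. The fallback sets out from 3 and comes back at 6, using the protected route that is standard for this class of bromophenols. Compound 3 is methylated (MeI, K2CO3, DMF) to 2,3-dibromo-4,5-dimethoxybenzaldehyde F1. F1 is reduced (NaBH4, MeOH) to (2,3-dibromo-4,5-dimethoxyphenyl)methanol F2. F2 alkylates 1,3,5-trimethoxybenzene (COc1cc(OC)cc(OC)c1; AlCl3, CH2Cl2, 0 °C) to give 2-(2,3-dibromo-4,5-dimethoxybenzyl)-1,3,5-trimethoxybenzene F3. Global demethylation with BBr3 (CH2Cl2, −78 → 20 °C) gives 6.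

**Further compounds**
F0 | step 1 | none | none
F1 | step 2 | 2,3-dibromo-4,5-dimethoxybenzaldehyde | COc1cc(C=O)c(Br)c(Br)c1OC
F2 | step 2 | (2,3-dibromo-4,5-dimethoxyphenyl)methanol | COc1cc(CO)c(Br)c(Br)c1OC
F3 | step 2 | 2-(2,3-dibromo-4,5-dimethoxybenzyl)-1,3,5-trimethoxybenzene | COc1cc(OC)c(Cc2cc(OC)c(OC)c(Br)c2Br)c(OC)c1
F4 | step 3 | 3,4-dibromo-5-[(3-bromo-2,4,6-trimethoxyphenyl)methyl]benzene-1,2-diol | COc1cc(OC)c(Br)c(OC)c1Cc1cc(O)c(O)c(Br)c1Br
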